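**Retrosynthetic overview**
- The acid comes from its methyl ester; the secondary methyl on ring B comes from a ketone (methylenation, then hydrogen-atom-transfer hydrogenation).
- Key disconnection: the benzylic C–C bond at the ring B quaternary carbon, made from the enolate of a cis-decalone and an o-quinone methide released by light from a phenolic benzylammonium salt.
- Ring B is formed second, by Robinson annulation of ethyl vinyl ketone onto the ring A cyclohexanone, then cis-selective enone hydrogenation.
- Ring A is formed first: its cyclohexanone arises by opening the cyclobutane of a pinane ketone, so that the gem-dimethyl bridge becomes the isopropylidene.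
- The pinane ketone comes from (+)-verbenone by vinylogous aldol with methyl glyoxylate, hydrogenation anti to the bridge (first stereocentre, which relays all others) and α-methylation.

Assumption: (1R,5R)-(+)-verbenone is bought (it is also one step from (+)-α-pinene). Decalin locants in the Why lines are naphthalene locants: C1 side chain, C2 isopropylidene, C4a ring-fusion H, C5 benzyl/methyl, C6 secondary methyl, C8a angular methyl. The route has not been run; the stereochemical outcomes of steps 4, 6, 8 and 10 are predictions from conformational analysis.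

**Step 1**
Reactants: 1 (1R,5R)-(+)-verbenone; 2 methyl glyoxylate
Product: 3 methyl (2E)-3-[(1S,5R)-6,6-dimethyl-4-oxobicyclo[3.1.1]hept-2-en-2-yl]prop-2-enoate
Conditions: NaOMe, MeOH, 0 → 25 °C
Reagents that add atoms: none
Why: Vinylogous (γ-selective) aldol condensation: the extended dienolate of the β-methyl enone attacks the unenolisable aldehyde through its γ-methyl carbon and E1cB loss of water gives the conjugated E-dienoate; no stereocentre is made.

**Step 2**
Reactants: 3
Product: 4 methyl 3-[(1R,2S,5R)-6,6-dimethyl-4-oxobicyclo[3.1.1]heptan-2-yl]propanoate (side chain syn to the gem-dimethyl bridge)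
Conditions: H2 (1 atm), Pd/C, EtOAc, 25 °C
Reagents that add atoms: none
Why: Heterogeneous catalytic hydrogenation saturates both C=C bonds; hydrogen reaches the ring alkene from the face opposite the gem-dimethyl bridge (as in verbenone to cis-verbanone), fixing the side-chain carbon as 2S, the centre that relays all later stereocentres.

**Step 3**
Reactants: 4
Product: 5 methyl 3-[(1R,2R,3S,5R)-3,6,6-trimethyl-4-oxobicyclo[3.1.1]heptan-2-yl]propanoate
Conditions: LiN(i-Pr)2, THF, −78 °C; MeI, −78 → −40 °C
Reagents that add atoms: iodomethane, CI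
Why: Kinetic enolate alkylation: only the C3 methylene can enolise (the other α-carbon is a bridgehead) and MeI enters anti to the bridge, trans to the chain; this centre is re-enolised in step 5, so its configuration is not critical.

**Step 4**
Reactants: 5
Product: 7 methyl 3-[(1S,2S)-2-methyl-3-oxo-6-(propan-2-ylidene)cyclohexyl]propanoate, via tertiary iodide silyl enol ether 6 (not isolated)
Conditions: Me3SiI, CH2Cl2, −40 °C; then NaOMe, MeOH, 0 °C
Reagents that add atoms: none
Why: Silyl-iodide activation of the ketone triggers Grob-type heterolysis of the strained cyclobutane bond between the α-bridgehead and CMe2 (the cleavage mode of nopinone-type ketones) to iodide 6, and acid-free E2 elimination gives mainly the Zaitsev isopropylidene; the side-chain stereocentre is β to the carbonyl and untouched, and the C2 methyl epimers both converge in step 5.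

**Step 5**
Reactants: 7; 8 ethyl vinyl ketone
Product: 10 methyl 3-[(1R,8aS)-5,8a-dimethyl-6-oxo-2-(propan-2-ylidene)-1,2,3,4,6,7,8,8a-octahydronaphthalen-1-yl]propanoate, via Michael adduct diketone 9 (not isolated)
Conditions: NaOMe, MeOH, −10 → 65 °C
Reagents that add atoms: none
Why: Robinson annulation (Michael addition, then aldol condensation): the more substituted enolate adds to the enone anti to the neighbouring side chain, which A(1,3) strain with the isopropylidene holds axial, so the new quaternary carbon carries its methyl cis to the chain.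

**Step 6**
Reactants: 10
Product: 11 methyl 3-[(1S,4aS,5R,8aR)-5,8a-dimethyl-6-oxo-2-(propan-2-ylidene)decahydronaphthalen-1-yl]propanoate (cis-fused)
Conditions: H2 (1 atm), Pd/C, EtOAc/pyridine, 25 °C
Reagents that add atoms: none
Why: Heterogeneous hydrogenation of a Wieland–Miescher-type enone: the A(1,3)-locked, folded ring A should expose the face carrying the angular methyl, so H adds to C4a cis to that methyl (cis-decalone); the tetrasubstituted isopropylidene is not reduced at 1 atm and the C5 centre is re-enolised in step 8.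

**Step 7**
Reactants: 12 4-methoxy-2-methylphenol
Product: 14 [(2-hydroxy-5-methoxy-3-methylphenyl)methyl]trimethylazanium iodide, via Mannich base 13 (not isolated)
Conditions: aq. CH2O, aq. Me2NH, EtOH, 80 °C; then MeI, acetone, 25 °C
Reagents that add atoms: formaldehyde, C=O; dimethylamine, CNC; iodomethane, CI
Why: Phenolic Mannich reaction at the only free ortho position (para is blocked by OMe), then Menshutkin N-methylation; no stereocentre.

**Step 8**
Reactants: 11; 14
Product: 16 methyl 3-[(1S,4aR,5R,8aS)-5-[(2-hydroxy-5-methoxy-3-methylphenyl)methyl]-5,8a-dimethyl-6-oxo-2-(propan-2-ylidene)decahydronaphthalen-1-yl]propanoate, via thermodynamic potassium enolate 15 (not isolated)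
Conditions: KN(SiMe3)2 (1 equiv), THF, 0 → 25 °C; 14 pre-mixed with KN(SiMe3)2 (1 equiv) in DMF, −40 °C; hν (λ > 300 nm), −40 °C; aq. NH4Cl
Reagents that add atoms: none
Why: Proposed new method: at −40 °C the phenolate–ammonium betaine should be thermally inert but on irradiation expel NMe3 to give the o-quinone methide in low stationary concentration, which is captured by the tetrasubstituted α-carbon of equilibrated enolate 15 from the face anti to the axial angular methyl (conformation fixed by the A(1,3) strain in ring A), forming the benzylic C–C bond and the C5 quaternary stereocentre with rearomatisation as driving force; the closest known reactions are thermal C-alkylation of enolates by phenolic Mannich-base methiodides and photochemical release of o-quinone methides from such salts for trapping by heteroatom nucleophiles and enol ethers.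

**Step 9**
Reactants: 16
Product: 17 methyl 3-[(1S,4aR,5R,8aS)-5-[(2-hydroxy-5-methoxy-3-methylphenyl)methyl]-5,8a-dimethyl-6-methylidene-2-(propan-2-ylidene)decahydronaphthalen-1-yl]propanoate
Conditions: Ph3PCH3Br, KN(SiMe3)2, THF, 0 → 65 °C
Reagents that add atoms: methyltriphenylphosphonium bromide, C[P+](c1ccccc1)(c1ccccc1)c1ccccc1.[Br-]
Why: Wittig methylenation with salt-free methylidenetriphenylphosphorane, which tolerates the α-quaternary ketone, the methyl ester and the phenoxide; no stereocentre.

**Step 10**
Reactants: 17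
Product: 18 methyl 3-[(1S,4aS,5S,6R,8aR)-5-[(2-hydroxy-5-methoxy-3-methylphenyl)methyl]-5,6,8a-trimethyl-2-(propan-2-ylidene)decahydronaphthalen-1-yl]propanoate
Conditions: Mn(dpm)3 (cat.), PhSiH3, t-BuOOH, i-PrOH, 22 °C
Reagents that add atoms: none
Why: Metal-hydride hydrogen-atom-transfer (Mukaiyama-type) hydrogenation: H• adds only to the CH2 terminus of the 1,1-disubstituted alkene (the tetrasubstituted isopropylidene is inert) and the tertiary radical is quenched under thermodynamic control, possibly helped by H-transfer from the phenol on the same face, giving the equatorial C6 methyl cis to the C5 and C8a methyls.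

**Step 11**
Reactants: 18
Product: 19 3-[(1S,4aS,5S,6R,8aR)-5-[(2-hydroxy-5-methoxy-3-methylphenyl)methyl]-5,6,8a-trimethyl-2-(propan-2-ylidene)decahydronaphthalen-1-yl]propanoic acid (CNP0299684.4)
Conditions: LiOH, THF/MeOH/H2O, 40 °C; then aq. HCl to pH 3
Reagents that add atoms: lithium hydroxide, [Li+].[OH-]
Why: Saponification (BAc2) and mild acidification; no stereocentre is α to the carboxyl group, and the phenol and tetrasubstituted alkene are inert.

**Compound list**
1 | (1R,5R)-(+)-verbenone, (1R,5R)-4,6,6-trimethylbicyclo[3.1.1]hept-3-en-2-one | CC1=CC(=O)[C@@H]2C[C@H]1C2(C)C | starting material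
2 | methyl glyoxylate (methyl 2-oxoacetate) | COC(=O)C=O | starting material
3 | methyl (2E)-3-[(1S,5R)-6,6-dimethyl-4-oxobicyclo[3.1.1]hept-2-en-2-yl]prop-2-enoate | COC(=O)/C=C/C1=CC(=O)[C@@H]2C[C@H]1C2(C)C | intermediate
4 | methyl 3-[(1R,2S,5R)-6,6-dimethyl-4-oxobicyclo[3.1.1]heptan-2-yl]propanoate | COC(=O)CC[C@H]1CC(=O)[C@@H]2C[C@H]1C2(C)C | intermediate
5 | methyl 3-[(1R,2R,3S,5R)-3,6,6-trimethyl-4-oxobicyclo[3.1.1]heptan-2-yl]propanoate | COC(=O)CC[C@H]1[C@H](C)C(=O)[C@@H]2C[C@H]1C2(C)C | intermediate
6 | methyl 3-[(1S,2S,6R)-6-(2-iodopropan-2-yl)-2-methyl-3-(trimethylsilyloxy)cyclohex-3-en-1-yl]propanoate | COC(=O)CC[C@H]1[C@H](C)C(O[Si](C)(C)C)=CC[C@H]1C(C)(C)I | intermediate (not isolated)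
7 | methyl 3-[(1S,2S)-2-methyl-3-oxo-6-(propan-2-ylidene)cyclohexyl]propanoate (C2 epimerisable) | COC(=O)CC[C@H]1[C@H](C)C(=O)CCC1=C(C)C | intermediate
8 | ethyl vinyl ketone (pent-1-en-3-one) | CCC(=O)C=C | starting material
9 | methyl 3-[(1R,2S)-2-methyl-3-oxo-2-(3-oxopentyl)-6-(propan-2-ylidene)cyclohexyl]propanoate | COC(=O)CC[C@H]1[C@](C)(CCC(=O)CC)C(=O)CCC1=C(C)C | intermediate (not isolated)
10 | methyl 3-[(1R,8aS)-5,8a-dimethyl-6-oxo-2-(propan-2-ylidene)-1,2,3,4,6,7,8,8a-octahydronaphthalen-1-yl]propanoate | CC1=C2CCC(=C(C)C)[C@@H](CCC(=O)OC)[C@]2(C)CCC1=O | intermediate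
11 | methyl 3-[(1S,4aS,5R,8aR)-5,8a-dimethyl-6-oxo-2-(propan-2-ylidene)decahydronaphthalen-1-yl]propanoate | C[C@@H]1[C@@H]2CCC(=C(C)C)[C@@H](CCC(=O)OC)[C@]2(C)CCC1=O | intermediate
12 | 4-methoxy-2-methylphenol | COc1ccc(O)c(C)c1 | starting material
13 | 2-[(dimethylamino)methyl]-4-methoxy-6-methylphenol | COc1cc(C)c(O)c(CN(C)C)c1 | intermediate (not isolated)
14 | [(2-hydroxy-5-methoxy-3-methylphenyl)methyl]trimethylazanium iodide | COc1cc(C)c(O)c(C[N+](C)(C)C)c1.[I-] | intermediate
15 | potassium enolate of 11 (enolate C=C between C5 and C6, O− on C6) | CC1=C([O-])CC[C@@]2(C)[C@H](CCC(=O)OC)C(=C(C)C)CC[C@@H]12.[K+] | intermediate (not isolated)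
16 | methyl 3-[(1S,4aR,5R,8aS)-5-[(2-hydroxy-5-methoxy-3-methylphenyl)methyl]-5,8a-dimethyl-6-oxo-2-(propan-2-ylidene)decahydronaphthalen-1-yl]propanoate | COc1cc(C)c(O)c(C[C@]2(C)[C@@H]3CCC(=C(C)C)[C@@H](CCC(=O)OC)[C@]3(C)CCC2=O)c1 | intermediate
17 | methyl 3-[(1S,4aR,5R,8aS)-5-[(2-hydroxy-5-methoxy-3-methylphenyl)methyl]-5,8a-dimethyl-6-methylidene-2-(propan-2-ylidene)decahydronaphthalen-1-yl]propanoate | COc1cc(C)c(O)c(C[C@]2(C)[C@@H]3CCC(=C(C)C)[C@@H](CCC(=O)OC)[C@]3(C)CCC2=C)c1 | intermediate
18 | methyl 3-[(1S,4aS,5S,6R,8aR)-5-[(2-hydroxy-5-methoxy-3-methylphenyl)methyl]-5,6,8a-trimethyl-2-(propan-2-ylidene)decahydronaphthalen-1-yl]propanoate | COc1cc(C)c(O)c(C[C@]2(C)[C@@H]3CCC(=C(C)C)[C@@H](CCC(=O)OC)[C@]3(C)CC[C@H]2C)c1 | intermediate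
19 | 3-[(1S,4aS,5S,6R,8aR)-5-[(2-hydroxy-5-methoxy-3-methylphenyl)methyl]-5,6,8a-trimethyl-2-(propan-2-ylidene)decahydronaphthalen-1-yl]propanoic acid | COc1cc(C)c(O)c(C[C@]2(C)[C@@H]3CCC(=C(C)C)[C@@H](CCC(=O)O)[C@]3(C)CC[C@H]2C)c1 | target

**Totals**
Total step count: 11. Longest linear sequence: 10 steps (1–6, then 8–11).

**Three steps most likely to fail**

Step 8 (the proposed new photochemical benzylation). It may fail through O-alkylation, attack at the less substituted α-carbon, or light absorption by the enolate. The fallback uses known enolate alkylation with a benzylic halide and sets out from 11, with the aryl part taken from Mannich base 13, isolated after the first half of step 7. Ethyl chloroformate (2.2 equiv, Et3N, CH2Cl2, 0 → 40 °C) acylates the phenol and then the amine, and chloride displaces the acylammonium group to give 2-(chloromethyl)-4-methoxy-6-methylphenyl ethyl carbonate F4. Enolate 15, made from 11 as in step 8, is alkylated thermally by F4 (NaI cat., THF, −20 → 25 °C) to methyl 3-[(1S,4aR,5R,8aS)-5-[[2-(ethoxycarbonyloxy)-5-methoxy-3-methylphenyl]methyl]-5,8a-dimethyl-6-oxo-2-(propan-2-ylidene)decahydronaphthalen-1-yl]propanoate F5. K2CO3 in MeOH removes the carbonate and the route is rejoined at 16.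

Step 4 (regiochemistry of the elimination: isopropylidene against isopropenyl, and alkene migration if any acid is present). The fallback sets out from 5. The same Me3SiI cleavage to 6 is followed by DBU (toluene, 60 °C) and aqueous work-up, accepting the less substituted alkene, methyl 3-[(1R,2S,6R)-2-methyl-3-oxo-6-(prop-1-en-2-yl)cyclohexyl]propanoate F1. A cobalt-hydride hydrogen-atom-transfer isomerisation (Co(salen)Cl and PhSiH3, both catalytic, benzene, 25 °C) then moves the double bond by one position into the tetrasubstituted site, where it stops reacting, and the route is rejoined at 7.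

Step 6 (face selectivity of the enone hydrogenation, and possible migration of the isopropylidene on palladium). The fallback sets out from 10. NaBH4 with CeCl3·7H2O (MeOH, −78 °C) gives the allylic alcohol with OH cis to the angular methyl, methyl 3-[(1R,6R,8aS)-6-hydroxy-5,8a-dimethyl-2-(propan-2-ylidene)-1,2,3,4,6,7,8,8a-octahydronaphthalen-1-yl]propanoate F2. Hydroxyl-directed hydrogenation with [Ir(cod)(PCy3)(py)]PF6 and H2 (CH2Cl2, 25 °C) delivers both hydrogens from the OH face to give the cis-fused methyl 3-[(1S,4aS,5R,6R,8aR)-6-hydroxy-5,8a-dimethyl-2-(propan-2-ylidene)decahydronaphthalen-1-yl]propanoate F3. Dess–Martin periodinane (CH2Cl2, 25 °C) oxidises the alcohol and the route is rejoined at 11.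

**Further compounds**
F1 | step 4 | methyl 3-[(1R,2S,6R)-2-methyl-3-oxo-6-(prop-1-en-2-yl)cyclohexyl]propanoate | COC(=O)CC[C@H]1[C@H](C)C(=O)CC[C@H]1C(C)=C
F2 | step 6 | methyl 3-[(1R,6R,8aS)-6-hydroxy-5,8a-dimethyl-2-(propan-2-ylidene)-1,2,3,4,6,7,8,8a-octahydronaphthalen-1-yl]propanoate | CC1=C2CCC(=C(C)C)[C@@H](CCC(=O)OC)[C@]2(C)CC[C@H]1O
F3 | step 6 | methyl 3-[(1S,4aS,5R,6R,8aR)-6-hydroxy-5,8a-dimethyl-2-(propan-2-ylidene)decahydronaphthalen-1-yl]propanoate | C[C@@H]1[C@@H]2CCC(=C(C)C)[C@@H](CCC(=O)OC)[C@]2(C)CC[C@H]1O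
F4 | step 8 | 2-(chloromethyl)-4-methoxy-6-methylphenyl ethyl carbonate | CCOC(=O)Oc1c(C)cc(OC)cc1CCl
F5 | step 8 | methyl 3-[(1S,4aR,5R,8aS)-5-[[2-(ethoxycarbonyloxy)-5-methoxy-3-methylphenyl]methyl]-5,8a-dimethyl-6-oxo-2-(propan-2-ylidene)decahydronaphthalen-1-yl]propanoate | CCOC(=O)Oc1c(C)cc(OC)cc1C[C@]1(C)[C@@H]2CCC(=C(C)C)[C@@H](CCC(=O)OC)[C@]2(C)CCC1=O
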